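**Retrosynthetic overview**
- The C3' ketone is traced back to the norbornene C3'=C4' of a Diels–Alder dimer (10). Cutting C2–C2' and C3–C5' gives two molecules of one monomer, the 10β-hydroxyguaia-2,4-dien-12,6α-olide 9.
- 9 arises by a [1,5]-hydrogen shift from dienol 8, which comes from the 1β,10β-epoxyguai-3-enolide 6 by opening the epoxide toward C2. 6 comes from the 4α-hydroxyguai-1(10)-enolide 3 by epoxidation and dehydration.
- Feature used: in each C15 half the ring-fusion bond C1–C5 is shared by the five-membered ring A (C1–C5) and the seven-membered ring B (C1, C10, C9, C8, C7, C6, C5). Cutting it leaves a ten-membered germacranolide, and parthenolide already holds the C6/C7 trans-lactone and a 4,5-epoxide placed to close this bond.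
- Ring order: lactones (purchased), then rings A and B of each half together in the transannular cyclisation 2 → 3, then the norbornane by dimerisation; the ketone comes last.

Key step: step 2

Remark on numbering: guaiane numbering is used; in the dimers unprimed locants belong to the half that reacts as dienophile (it keeps C4=C5) and primed locants to the half that reacts as diene. α/β refer to the usual guaianolide drawing (H7 α, C6–O α).
Assumption: the peracid is taken to attack C1=C10 of 3 on the β face, anti to the 4α-hydroxyl, as is usual for 4α-hydroxyguai-1(10)-enolides; the fallback for step 3 covers the other case.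

**Step 1**
Reactants: 1 parthenolide
Product: 2 11βH,13-dihydroparthenolide (4α,5β-epoxy-11βH-germacr-1(10)E-en-12,6α-olide)
Conditions: NaBH4, MeOH, 0 °C
Reagents that add atoms: none
Why: Conjugate hydride reduction of the α-methylene-γ-lactone, in which the enolate should be protonated at C11 on the β face to give the pseudo-equatorial 11α-methyl group, while the epoxide and the trisubstituted alkene are inert to NaBH4.

**Step 2**
Reactants: 2 11βH,13-dihydroparthenolide
Product: 3 4α-hydroxy-5αH,11βH-guai-1(10)-en-12,6α-olide
Conditions: BF3·OEt2 (20 mol%), CH2Cl2, 0 °C → rt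
Reagents that add atoms: none
Why: BF3 binds the epoxide oxygen and the C1=C10 π bond, held across the ring in the chair-like germacrane conformer, attacks C5 opposite the C5–O bond with Markovnikov polarity so that charge builds at tertiary C10, after which the C1 proton is lost to give the tetrasubstituted C1=C10 alkene. The closest known reaction type is the acid-mediated transannular epoxide–olefin cyclisation of 4,5-epoxygermacranolides to 4-hydroxyguai-1(10)-enolides. Ring A (C1–C5) closes 5-exo with respect to the alkene (C10 stays outside and carries the charge; at the epoxide the opening is SN2-like at C5), and the seven-membered ring B is the complementary 7-endo closure, that is, the remainder of the ten-membered ring. The one new stereocentre, C5, results from inversion at the epoxide carbon and is therefore fixed by the trans-4,5-epoxide, while C4 keeps its C–O bond and becomes the 4α-carbinol. The step needs C1–C5 rather than C10–C5 bonding and proton loss rather than capture of the C10 cation: only C1 can reach C5 through a five-membered transition state that leaves a tertiary cation, and the non-nucleophilic medium leaves elimination toward C1 as the exit.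

**Step 3**
Reactants: 3 4α-hydroxy-5αH,11βH-guai-1(10)-en-12,6α-olide; 4 3-chloroperoxybenzoic acid
Product: 5 1β,10β-epoxy-4α-hydroxy-5αH,11βH-guaian-12,6α-olide
Conditions: mCPBA, NaHCO3, CH2Cl2, 0 °C
Reagents that add atoms: 3-chloroperoxybenzoic acid, OOC(=O)c1cccc(Cl)c1
Why: Prilezhaev epoxidation of the only, electron-rich tetrasubstituted alkene, expected on the β face because the α face is screened by the pseudo-axial 5α-H, the α-oriented lactone oxygen at C6 and the 4α-hydroxyl, which fixes the β C10–O bond needed in both halves of the target.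

**Step 4**
Reactants: 5 1β,10β-epoxy-4α-hydroxy-5αH,11βH-guaian-12,6α-olide
Product: 6 1β,10β-epoxy-5αH,11βH-guai-3-en-12,6α-olide
Conditions: Martin sulfurane Ph2S[OC(CF3)2Ph]2, CH2Cl2, 0 °C → rt
Reagents that add atoms: none
Why: Sulfurane dehydration of the tertiary carbinol by anti elimination from the alkoxysulfonium ion, for which only H3β and the C15 hydrogens are anti to the 4α leaving group (H5 is syn), so the Zaitsev C3=C4 alkene should prevail under conditions neutral enough for the tetrasubstituted epoxide.

**Step 5**
Reactants: 6 1β,10β-epoxy-5αH,11βH-guai-3-en-12,6α-olide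
Product: 8 10β-hydroxy-5αH,11βH-guaia-1,3-dien-12,6α-olide (principal tautomer; used crude), via lithium lactone enolate 7 (not isolated)
Conditions: LiN(iPr)2 (3.5 equiv), THF, −78 → 0 °C; AcOH (3.5 equiv), THF, −78 °C
Reagents that add atoms: none
Why: Lithium amide-mediated syn β-elimination of an epoxide to an allylic alcohol, in which the first equivalent masks the lactone as its enolate and the lithium-bound amide then removes the C2 β-hydrogen, the only hydrogen syn to the epoxide oxygen that is also allylic, so that C1–O breaks, C1=C2 forms in conjugation with C3=C4 and the oxygen stays β on C10; C11 should be reprotonated from the β face as in step 1.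

**Step 6**
Reactants: 8 10β-hydroxy-5αH,11βH-guaia-1,3-dien-12,6α-olide (two molecules)
Product: 10 Diels–Alder dimer with bonds C2–C2' and C3–C5' (C3'=C4' norbornene; C4=C5 kept; 10β- and 10'β-carbinols), via 1αH-2,4-diene tautomer 9 (not isolated)
Conditions: neat (or concentrated in benzene), rt, dark, Ar, several days
Reagents that add atoms: none
Why: A suprafacial [1,5]-hydrogen shift carries the 5α-hydrogen to C1 (setting 1αH), and the resulting 2,4-diene should dimerise thermally as cyclopentadienes do, one molecule as diene (C2'=C3'–C4'=C5') and the C2=C3 bond of a second as dienophile, both on the α face (syn to H1, anti to the C10 carbinol branch) through the endo transition state that joins the unsubstituted termini C2 and C2', which sets C2, C3, C2' and C5' and places the C1' hydrogen syn to the new C2–C3 bridge.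

**Step 7**
Reactants: 10 Diels–Alder dimer; 11 hydrogen peroxide
Product: 13 3'-exo-hydroxy-3',4'-dihydro dimer (4'-H exo, 4'-methyl endo), via 3'-exo-borane 12 (not isolated)
Conditions: BH3·THF, THF, 0 °C; then 30% H2O2, NaH2PO4/Na2HPO4 buffer (pH 7), 0 °C → rt
Reagents that add atoms: hydrogen peroxide, OO
Why: Brown hydroboration–oxidation, in which the strained trisubstituted norbornene reacts far faster than the tetrasubstituted C4=C5 bond or the lactones, boron goes to the less substituted C3' and B–H adds syn from the exo face because the endo face is buried under the endo-fused cyclopentene of the other half (the 10'-oxygen over the exo face may deliver the borane as its alkoxyborane), so C4' receives its hydrogen exo and C–B oxidation with retention gives the exo alcohol.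

**Step 8**
Reactants: 13 3'-exo-hydroxy-3',4'-dihydro dimer
Product: 14 target (3'-oxo compound, CNP0243924.4)
Conditions: Dess–Martin periodinane, NaHCO3, CH2Cl2, 0 °C → rt
Reagents that add atoms: none
Why: Dess–Martin oxidation of the only secondary alcohol under buffered, non-enolising conditions should leave the two tertiary carbinols, both lactones and the C4' configuration next to the new ketone untouched.

**Compound list**
1 | parthenolide (4α,5β-epoxygermacra-1(10)E,11(13)-dien-12,6α-olide) | C/C/1=C\CC[C@@]2([C@H](O2)[C@@H]3[C@@H](CC1)C(=C)C(=O)O3)C | starting material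
2 | 11βH,13-dihydroparthenolide (11α-methyl) | C/C/1=C\CC[C@@]2([C@H](O2)[C@@H]3[C@@H](CC1)[C@H](C)C(=O)O3)C | intermediate
3 | 4α-hydroxy-5αH,11βH-guai-1(10)-en-12,6α-olide | CC1=C2CC[C@@](C)(O)[C@@H]2[C@H]3OC(=O)[C@@H](C)[C@@H]3CC1 | intermediate
4 | 3-chloroperoxybenzoic acid | OOC(=O)c1cccc(Cl)c1 | starting material
5 | 1β,10β-epoxy-4α-hydroxy-5αH,11βH-guaian-12,6α-olide | C[C@]12O[C@@]23CC[C@@](C)(O)[C@@H]3[C@H]4OC(=O)[C@@H](C)[C@@H]4CC1 | intermediate
6 | 1β,10β-epoxy-5αH,11βH-guai-3-en-12,6α-olide | C[C@]12O[C@@]23CC=C(C)[C@@H]3[C@H]4OC(=O)[C@@H](C)[C@@H]4CC1 | intermediate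
7 | lithium lactone enolate of 6 (C11=C12–OLi; not isolated) | C[C@]12O[C@@]23CC=C(C)[C@@H]3[C@H]4OC([O-])=C(C)[C@@H]4CC1.[Li+] | intermediate
8 | 10β-hydroxy-5αH,11βH-guaia-1,3-dien-12,6α-olide | C[C@@]1(O)C2=CC=C(C)[C@@H]2[C@H]3OC(=O)[C@@H](C)[C@@H]3CC1 | intermediate
9 | 10β-hydroxy-1αH,11βH-guaia-2,4-dien-12,6α-olide (not isolated) | C[C@@]1(O)[C@@H]2C=CC(C)=C2[C@H]3OC(=O)[C@@H](C)[C@@H]3CC1 | intermediate
10 | endo Diels–Alder dimer: C2–C2' and C3–C5' bonds on the α faces, C3'=C4' norbornene with C10' syn to it, C4=C5 retained, 10β-OH and 10'β-OH | CC1=C2[C@H]3OC(=O)[C@@H](C)[C@@H]3CC[C@](C)(O)[C@@H]2[C@H]2[C@H]3C=C(C)[C@]4([C@@H]3[C@@](C)(O)CC[C@H]3[C@H](C)C(=O)O[C@@H]34)[C@@H]12 | intermediate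
11 | hydrogen peroxide | OO | starting material
12 | 3'-exo-boryl-4'-exo-H adduct of 10 (drawn as R–BH2 with free hydroxyls, which are borate esters in the flask; not isolated) | CC1=C2[C@H]3OC(=O)[C@@H](C)[C@@H]3CC[C@](C)(O)[C@@H]2[C@H]2[C@H]3[C@H](B)[C@@H](C)[C@]4([C@@H]3[C@@](C)(O)CC[C@H]3[C@H](C)C(=O)O[C@@H]34)[C@@H]12 | intermediate
13 | 3'-exo-hydroxy-3',4'-dihydro dimer (4'-H exo, 4'-methyl endo) | CC1=C2[C@H]3OC(=O)[C@@H](C)[C@@H]3CC[C@](C)(O)[C@@H]2[C@H]2[C@H]3[C@H](O)[C@@H](C)[C@]4([C@@H]3[C@@](C)(O)CC[C@H]3[C@H](C)C(=O)O[C@@H]34)[C@@H]12 | intermediate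
14 | CNP0243924.4, the 3'-oxo-3',4'-dihydro dimer | CC1=C2[C@H]3OC(=O)[C@@H](C)[C@@H]3CC[C@](C)(O)[C@@H]2[C@H]2[C@H]3C(=O)[C@@H](C)[C@]4([C@@H]3[C@@](C)(O)CC[C@H]3[C@H](C)C(=O)O[C@@H]34)[C@@H]12 | target

**Step count**
Total steps: 8. Longest linear sequence: 8 steps (1 → 14); both halves of the dimer come from the same intermediate, so there is no convergent branch.

**Steps most likely to fail**

Step 5. The amide may remove a C14 or C9 hydrogen instead of the allylic C2 hydrogen, which cleaves C10–O and leaves the oxygen on C1. The lactone enolate may be protonated on the wrong face at C11. Excess base may deprotonate the cyclopentadiene, which can then expel the C6 oxygen. The fallback sets out from 6 and comes back at 8; it puts a carbonyl at C3 so that C1–O is the bond that must break. Hydroboration–oxidation of C3=C4 (BH3·THF; H2O2, pH 7) on the α face should give the 3α-alcohol F1. Dess–Martin oxidation gives the β,γ-epoxy ketone F2. Et3N opens it by E1cB to the γ-hydroxy enone F3, leaving the oxygen on C10. Luche reduction (NaBH4, CeCl3·7H2O, MeOH) from the α face gives the 3β-allylic alcohol F4. MsCl/Et3N sulfonylates only the secondary hydroxyl to give the mesylate F5, and DBU removes the anti 4α-hydrogen to give 8.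

Step 7. Approach of borane to the exo face may be slowed by the 10'-carbinol that sits over it, which would lead to low conversion, attack on the wrong alkene or reduction of the lactones. The fallback sets out from 10 and comes back at 14; it uses that hydroxyl as a director. OsO4·TMEDA (CH2Cl2, −78 °C; then aqueous Na2SO3), delivered by hydrogen bonding to the 10'-OH, should give the 3',4'-exo-diol F6. Parikh–Doering oxidation (SO3·pyridine, DMSO, iPr2NEt) of its secondary hydroxyl gives the α-ketol F7. SmI2 (THF/MeOH, −78 °C) cleaves the tertiary C4'–O bond, and protonation of the samarium enolate on the open exo face (or equilibration of the now enolisable C4') gives 14.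

Step 3. The 4α-hydroxyl may deliver the peracid by hydrogen bonding to the α face, which would give the 1α,10α-epoxide and in the end the 10-epimeric carbinols. The fallback sets out from 3 and comes back at 6; it reverses the order. Martin sulfurane dehydration first gives guaia-1(10),3-dien-12,6α-olide F8, which has no hydroxyl to bind the peracid. mCPBA (1 equiv, CH2Cl2, −20 °C) then attacks the more electron-rich tetrasubstituted C1=C10 bond under steric control of the ring alone.

**Further compounds**
F1 | step 5 | 1β,10β-epoxy-3α-hydroxy-4αH,5αH,11βH-guaian-12,6α-olide | C[C@]12O[C@@]23C[C@@H](O)[C@H](C)[C@@H]3[C@H]4OC(=O)[C@@H](C)[C@@H]4CC1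
F2 | step 5 | 1β,10β-epoxy-3-oxo-4αH,5αH,11βH-guaian-12,6α-olide | C[C@]12O[C@@]23CC(=O)[C@H](C)[C@@H]3[C@H]4OC(=O)[C@@H](C)[C@@H]4CC1
F3 | step 5 | 10β-hydroxy-3-oxo-4αH,5αH,11βH-guai-1-en-12,6α-olide | C[C@@]1(O)C2=CC(=O)[C@H](C)[C@@H]2[C@H]3OC(=O)[C@@H](C)[C@@H]3CC1
F4 | step 5 | 3β,10β-dihydroxy-4αH,5αH,11βH-guai-1-en-12,6α-olide | C[C@@]1(O)C2=C[C@H](O)[C@H](C)[C@@H]2[C@H]3OC(=O)[C@@H](C)[C@@H]3CC1
F5 | step 5 | 3β-methanesulfonate of F4 | C[C@@]1(O)C2=C[C@H](OS(C)(=O)=O)[C@H](C)[C@@H]2[C@H]3OC(=O)[C@@H](C)[C@@H]3CC1
F6 | step 7 | 3',4'-exo-dihydroxy-3',4'-dihydro dimer (4'-methyl endo) | CC1=C2[C@H]3OC(=O)[C@@H](C)[C@@H]3CC[C@](C)(O)[C@@H]2[C@H]2[C@H]3[C@H](O)[C@](C)(O)[C@]4([C@@H]3[C@@](C)(O)CC[C@H]3[C@H](C)C(=O)O[C@@H]34)[C@@H]12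
F7 | step 7 | 4'-exo-hydroxy-3'-oxo-3',4'-dihydro dimer | CC1=C2[C@H]3OC(=O)[C@@H](C)[C@@H]3CC[C@](C)(O)[C@@H]2[C@H]2[C@H]3C(=O)[C@](C)(O)[C@]4([C@@H]3[C@@](C)(O)CC[C@H]3[C@H](C)C(=O)O[C@@H]34)[C@@H]12
F8 | step 3 | 5αH,11βH-guaia-1(10),3-dien-12,6α-olide | CC1=C2CC=C(C)[C@@H]2[C@H]3OC(=O)[C@@H](C)[C@@H]3CC1
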